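The retrosynthesis cuts, in order: the propenyl C=C on ring B (back to a formyl group), the oxygen on C7 (back to a benzylic CH2), the bond from the C8 oxygen to ring B carbon C4', and last the ring A C1–C7 bond.
Enabling feature: carbonyl carbon C7 sits directly on ring A (3,4,5-trimethoxyphenyl). Its neighbour C8 carries one oxygen and one methyl group, so C7–C8–C9 plus that oxygen is propylene oxide once C7 is written as CH2.
Forward: no ring is formed. Ring A is joined to the C3 chain by epoxide opening, and ring B is placed on the C8 oxygen from a diaryliodonium salt. C7 is then oxidised, and the two-carbon end of the propenyl group is added last.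
Stereochemistry: the only centre, C8 (S), is bought with (S)-propylene oxide. No later step breaks a bond at C8, and the ketone that makes C8–H acidic meets only non-basic reagents. The (E)-alkene comes from a Takai–Utimoto olefination.

Key step: step 2

Assumption: neolignan numbering is used (ring A = 3,4,5-trimethoxyphenyl, C7 = carbonyl carbon, C8 = stereocentre, C9 = its methyl, ring B = the phenoxy ring, C4' = its oxygen-bearing carbon). The [C@@H] centre of the target reads as (S) by the ranking O > C7 > CH3 > H.

Step 1
Reactants: 1 5-bromo-1,2,3-trimethoxybenzene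
Product: 2 3,4,5-trimethoxyphenylmagnesium bromide (titrated THF stock solution)
Conditions: Mg turnings, I2 (crystal), THF, 50 °C → reflux
Reagents that add atoms: magnesium, [Mg]
Why: Grignard reagent formation by insertion of magnesium into the aryl C–Br bond, to which the three methyl ethers are inert.

Step 2
Reactants: 2 3,4,5-trimethoxyphenylmagnesium bromide; 3 (S)-propylene oxide
Product: 5 (S)-1-(3,4,5-trimethoxyphenyl)propan-2-ol, via bromomagnesium alkoxide 4 (not isolated)
Conditions: CuI (10 mol %), THF, −30 → 0 °C; aq. NH4Cl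
Reagents that add atoms: none
Why: Transmetallation of 2 to CuI gives a magnesium arylcuprate of monovalent copper that attacks the oxirane by SN2 at the unsubstituted carbon, passes through a trivalent aryl(alkyl)copper species and reductively eliminates, forming the ring A C1–C7 bond and returning copper to the cycle. The closest known reaction type is the copper-catalysed opening of terminal epoxides by aryl Grignard reagents. No ring is closed and no stereocentre is created: C8 is C2 of 3, none of its bonds is touched and the ranking O > CH2 > CH3 is unchanged, so (S)-3 should give (S)-5. The selectivity needed is regiochemical, CH2 against CH(CH3), and it rests on the steric contrast between the two oxirane carbons, which a soft cuprate distinguishes far better than the bare Grignard reagent. Copper catalysis and the low temperature also keep the Lewis-acidic magnesium halide from converting 3 into bromohydrin or propanal. Aqueous NH4Cl then releases 5 from alkoxide 4.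

Step 3
Reactants: 6 4-bromo-3,5-dimethoxybenzaldehyde
Product: 7 2-bromo-5-(dimethoxymethyl)-1,3-dimethoxybenzene
Conditions: HC(OMe)3, TsOH·H2O (cat.), MeOH, reflux; NaHCO3
Reagents that add atoms: trimethyl orthoformate, COC(OC)OC
Why: Acid-catalysed acetalisation, driven by the orthoester as water scavenger, masks the formyl group that n-BuLi would otherwise attack in the next step.

Step 4
Reactants: 7 2-bromo-5-(dimethoxymethyl)-1,3-dimethoxybenzene
Product: 10 4-iodo-3,5-dimethoxybenzaldehyde, via aryllithium 8 (not isolated), via iodo acetal 9 (not isolated)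
Conditions: n-BuLi, THF, −78 °C; I2, −78 °C → rt; aq. Na2S2O3; 1 M HCl, THF, rt
Reagents that add atoms: iodine, [I][I]; water, O
Why: Bromine–lithium exchange at −78 °C gives an aryllithium held between two methoxy groups, iodine quenches it at the same carbon and dilute acid hydrolyses the acetal, so the halogen is swapped with no regiochemical ambiguity.

Step 5
Reactants: 10 4-iodo-3,5-dimethoxybenzaldehyde; 11 1,3,5-trimethoxybenzene
Product: 13 (4-formyl-2,6-dimethoxyphenyl)(2,4,6-trimethoxyphenyl)iodonium p-toluenesulfonate, via hydroxy(tosyloxy)iodoarene 12 (not isolated)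
Conditions: mCPBA (1.0 equiv), TsOH·H2O (1.0 equiv), MeCN, 50 °C; then 11, 50 °C → rt; Et2O trituration
Reagents that add atoms: p-toluenesulfonic acid monohydrate, Cc1ccc(S(=O)(=O)O)cc1.O
Why: One-pot diaryliodonium salt synthesis in which the peracid and TsOH raise the iodoarene to trivalent iodine faster than the peracid attacks the aldehyde (flanked only by meta-alkoxy groups), the very nucleophilic arene 11 then bonds to iodine by electrophilic aromatic substitution at one of its three equivalent CH positions, and a single equivalent of TsOH leaves no free strong acid to condense 11 onto the formyl group.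

Step 6
Reactants: 5 (S)-1-(3,4,5-trimethoxyphenyl)propan-2-ol; 13 (4-formyl-2,6-dimethoxyphenyl)(2,4,6-trimethoxyphenyl)iodonium p-toluenesulfonate
Product: 15 4-{[(2S)-1-(3,4,5-trimethoxyphenyl)propan-2-yl]oxy}-3,5-dimethoxybenzaldehyde, via sodium alkoxide 14 (not isolated)
Conditions: NaH (1.0 equiv), TBME, 0 °C → rt; 13 (1.2 equiv), rt → 50 °C
Reagents that add atoms: none
Why: Metal-free O-arylation of an aliphatic alkoxide with an unsymmetrical diaryliodonium salt (ligand exchange at iodine, then ligand coupling), in which the formyl-bearing ring is transferred because it is much the electron-poorer of two equally ortho-crowded aryl ligands, neither ring has an ortho hydrogen so no aryne can form, C7 is still CH2 so C8–H is not acidic, and only the O–H bond of 5 is broken so the (S) configuration is retained.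

Step 7
Reactants: 15 4-{[(2S)-1-(3,4,5-trimethoxyphenyl)propan-2-yl]oxy}-3,5-dimethoxybenzaldehyde
Product: 17 4-{[(2S)-1-oxo-1-(3,4,5-trimethoxyphenyl)propan-2-yl]oxy}-3,5-dimethoxybenzaldehyde, via C7 carbinol 16 (not isolated)
Conditions: DDQ (2.5 equiv), 1,4-dioxane–H2O (10:1), rt → 60 °C
Reagents that add atoms: water, O
Why: DDQ benzylic oxidation of a methoxy-activated alkylarene in wet solvent, in which hydride abstraction from C7 gives a cation stabilised by the para-methoxy group of ring A, water traps it as carbinol 16 and a second, easier hydride abstraction gives the aryl ketone, while ring B is deactivated by its formyl group and has no benzylic C–H, and the non-basic medium should leave the now enolisable C8 untouched.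

Step 8
Reactants: 17 4-{[(2S)-1-oxo-1-(3,4,5-trimethoxyphenyl)propan-2-yl]oxy}-3,5-dimethoxybenzaldehyde
Product: 18 (2S)-2-{2,6-dimethoxy-4-[(1E)-prop-1-en-1-yl]phenoxy}-1-(3,4,5-trimethoxyphenyl)propan-1-one (CNP0118388.1)
Conditions: CrCl2 (8 equiv), CH3CHI2 (2 equiv), THF, 0 °C → rt
Reagents that add atoms: 1,1-diiodoethane, CC(I)I
Why: Takai–Utimoto ethylidenation, whose gem-dichromium reagent adds to aldehydes much faster than to ketones, is practically non-basic so C8 should not epimerise, and eliminates from the less crowded β-oxido organochromium adduct to give the (E)-propenyl group.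

Compound list
1 | 5-bromo-1,2,3-trimethoxybenzene | COc1cc(Br)cc(OC)c1OC | starting material
2 | 3,4,5-trimethoxyphenylmagnesium bromide | COc1cc([Mg]Br)cc(OC)c1OC | intermediate
3 | (S)-propylene oxide | C[C@H]1CO1 | starting material
4 | bromomagnesium (S)-1-(3,4,5-trimethoxyphenyl)propan-2-olate | C[C@H](O[Mg]Br)Cc1cc(OC)c(OC)c(OC)c1 | intermediate
5 | (S)-1-(3,4,5-trimethoxyphenyl)propan-2-ol | C[C@H](O)Cc1cc(OC)c(OC)c(OC)c1 | intermediate
6 | 4-bromo-3,5-dimethoxybenzaldehyde | COc1cc(C=O)cc(OC)c1Br | starting material
7 | 2-bromo-5-(dimethoxymethyl)-1,3-dimethoxybenzene | COC(OC)c1cc(OC)c(Br)c(OC)c1 | intermediate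
8 | [4-(dimethoxymethyl)-2,6-dimethoxyphenyl]lithium | COC(OC)c1cc(OC)c([Li])c(OC)c1 | intermediate
9 | 5-(dimethoxymethyl)-2-iodo-1,3-dimethoxybenzene | COC(OC)c1cc(OC)c(I)c(OC)c1 | intermediate
10 | 4-iodo-3,5-dimethoxybenzaldehyde | COc1cc(C=O)cc(OC)c1I | intermediate
11 | 1,3,5-trimethoxybenzene | COc1cc(OC)cc(OC)c1 | starting material
12 | 4-[hydroxy(tosyloxy)iodo]-3,5-dimethoxybenzaldehyde | COc1cc(C=O)cc(OC)c1I(O)OS(=O)(=O)c1ccc(C)cc1 | intermediate
13 | (4-formyl-2,6-dimethoxyphenyl)(2,4,6-trimethoxyphenyl)iodonium p-toluenesulfonate | COc1cc(OC)cc(OC)c1[I+]c1c(OC)cc(C=O)cc1OC.Cc1ccc(S(=O)(=O)[O-])cc1 | intermediate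
14 | sodium (S)-1-(3,4,5-trimethoxyphenyl)propan-2-olate | C[C@H]([O-])Cc1cc(OC)c(OC)c(OC)c1.[Na+] | intermediate
15 | 4-{[(2S)-1-(3,4,5-trimethoxyphenyl)propan-2-yl]oxy}-3,5-dimethoxybenzaldehyde | C[C@H](Oc1c(OC)cc(C=O)cc1OC)Cc1cc(OC)c(OC)c(OC)c1 | intermediate
16 | 4-{[(2S)-1-hydroxy-1-(3,4,5-trimethoxyphenyl)propan-2-yl]oxy}-3,5-dimethoxybenzaldehyde (C7 epimers) | C[C@H](Oc1c(OC)cc(C=O)cc1OC)C(O)c1cc(OC)c(OC)c(OC)c1 | intermediate
17 | 4-{[(2S)-1-oxo-1-(3,4,5-trimethoxyphenyl)propan-2-yl]oxy}-3,5-dimethoxybenzaldehyde | C[C@H](Oc1c(OC)cc(C=O)cc1OC)C(=O)c1cc(OC)c(OC)c(OC)c1 | intermediate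
18 | (2S)-2-{2,6-dimethoxy-4-[(1E)-prop-1-en-1-yl]phenoxy}-1-(3,4,5-trimethoxyphenyl)propan-1-one | C/C=C/c1cc(OC)c(O[C@@H](C)C(=O)c2cc(OC)c(OC)c(OC)c2)c(OC)c1 | target

Total step count: 8. Longest linear sequence: 6 (steps 3, 4, 5, 6, 7, 8).

Steps most likely to fail

**Step 7.**
- What may go wrong: hydride abstraction may be slow, because the C8 aryloxy group destabilises the developing C7 cation and the central methoxy group of ring A is twisted out of conjugation.
- The cation may also lose the C8 proton, which leads to enol ether formation and ether cleavage.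
- Prolonged heating in the presence of the acidic hydroquinone may enolise the product and erode C8.
- Fallback: ring A is given a stronger activating group, a free para-phenol, so that C7 is oxygenated through a p-quinone methide. The fallback sets out from 3 and 13 and comes back at 17.
- Commercial 4-bromo-2,6-dimethoxyphenol (COc1cc(Br)cc(OC)c1O) is protected with MOMCl and i-Pr2NEt as 5-bromo-1,3-dimethoxy-2-(methoxymethoxy)benzene F1.
- Magnesium in THF converts this into [3,5-dimethoxy-4-(methoxymethoxy)phenyl]magnesium bromide F2, which opens 3 under the CuI catalysis of step 2 to give (S)-1-[3,5-dimethoxy-4-(methoxymethoxy)phenyl]propan-2-ol F3.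
- NaH and 13, as in step 6, should give 4-({(2S)-1-[3,5-dimethoxy-4-(methoxymethoxy)phenyl]propan-2-yl}oxy)-3,5-dimethoxybenzaldehyde F4.
- Dilute HCl in THF frees 4-{[(2S)-1-(4-hydroxy-3,5-dimethoxyphenyl)propan-2-yl]oxy}-3,5-dimethoxybenzaldehyde F5.
- DDQ (2 equiv) in aqueous dioxane at 0 °C to rt dehydrogenates the phenol to 4-[(2S)-2-(4-formyl-2,6-dimethoxyphenoxy)propylidene]-2,6-dimethoxycyclohexa-2,5-dien-1-one F6.
- Water adds at C7 of F6, as it does to the quinone methides of lignin β-aryl ethers, giving 4-{[(2S)-1-hydroxy-1-(4-hydroxy-3,5-dimethoxyphenyl)propan-2-yl]oxy}-3,5-dimethoxybenzaldehyde F7.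
- The second equivalent of DDQ oxidises F7 to 4-{[(2S)-1-(4-hydroxy-3,5-dimethoxyphenyl)-1-oxopropan-2-yl]oxy}-3,5-dimethoxybenzaldehyde F8.
- The acidic phenol of F8 is methylated without base by trimethylsilyldiazomethane in toluene–MeOH, which gives 17.

**Step 6.**
- What may go wrong: hydride may transfer from the secondary alkoxide to the activated formyl group or to iodine, oxidising the carbinol to its ketone.
- Ligand coupling may be slow at an iodine centre flanked by four ortho-methoxy groups.
- The trimethoxyphenyl ligand may be transferred in competition with the desired ring.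
- Fallback: the polarity of the ether synthesis is reversed, with ring B as the nucleophile and C8 as the electrophile, and the inversion is compensated by the mirror-image epoxide. The fallback sets out from 2 and comes back at 15.
- Grignard reagent 2 opens commercial (R)-propylene oxide (C[C@@H]1CO1) under the conditions of step 2 to give (R)-1-(3,4,5-trimethoxyphenyl)propan-2-ol F9.
- A Mitsunobu reaction of F9 with commercial syringaldehyde (COc1cc(C=O)cc(OC)c1O), PPh3 and DIAD in toluene displaces the activated oxygen with inversion and should deliver (S)-15.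

**Step 8.**
- What may go wrong: the large excess of divalent chromium may transfer a single electron to the α-aryloxy ketone, cleaving the C8–O bond.
- The alkene geometry may be incompletely controlled.
- The trivalent chromium salts may promote enolisation by Lewis acid catalysis.
- Fallback: the alkene is built in two neutral, chromium-free operations. The fallback sets out from 17 and comes back at 18.
- Rhodium-catalysed methylenation (RhCl(PPh3)3 cat., PPh3, trimethylsilyldiazomethane, 2-propanol, THF, rt) is selective for aldehydes over ketones. It should give (2S)-2-(4-ethenyl-2,6-dimethoxyphenoxy)-1-(3,4,5-trimethoxyphenyl)propan-1-one F10.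
- Cross-metathesis of F10 with excess (Z)-but-2-ene uses the second-generation Hoveyda–Grubbs catalyst, RuCl2(H2IMes)(=CH-C6H4-2-O-i-Pr), in CH2Cl2 at 40 °C. It places the terminal methyl group under thermodynamic (E) control and gives 18.

Further compounds
F1 | step 7 | 5-bromo-1,3-dimethoxy-2-(methoxymethoxy)benzene | COCOc1c(OC)cc(Br)cc1OC
F2 | step 7 | [3,5-dimethoxy-4-(methoxymethoxy)phenyl]magnesium bromide | COCOc1c(OC)cc([Mg]Br)cc1OC
F3 | step 7 | (S)-1-[3,5-dimethoxy-4-(methoxymethoxy)phenyl]propan-2-ol | C[C@H](O)Cc1cc(OC)c(OCOC)c(OC)c1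
F4 | step 7 | 4-({(2S)-1-[3,5-dimethoxy-4-(methoxymethoxy)phenyl]propan-2-yl}oxy)-3,5-dimethoxybenzaldehyde | C[C@H](Oc1c(OC)cc(C=O)cc1OC)Cc1cc(OC)c(OCOC)c(OC)c1
F5 | step 7 | 4-{[(2S)-1-(4-hydroxy-3,5-dimethoxyphenyl)propan-2-yl]oxy}-3,5-dimethoxybenzaldehyde | C[C@H](Oc1c(OC)cc(C=O)cc1OC)Cc1cc(OC)c(O)c(OC)c1
F6 | step 7 | 4-[(2S)-2-(4-formyl-2,6-dimethoxyphenoxy)propylidene]-2,6-dimethoxycyclohexa-2,5-dien-1-one | C[C@H](Oc1c(OC)cc(C=O)cc1OC)C=C1C=C(OC)C(=O)C(OC)=C1
F7 | step 7 | 4-{[(2S)-1-hydroxy-1-(4-hydroxy-3,5-dimethoxyphenyl)propan-2-yl]oxy}-3,5-dimethoxybenzaldehyde (C7 epimers) | C[C@H](Oc1c(OC)cc(C=O)cc1OC)C(O)c1cc(OC)c(O)c(OC)c1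
F8 | step 7 | 4-{[(2S)-1-(4-hydroxy-3,5-dimethoxyphenyl)-1-oxopropan-2-yl]oxy}-3,5-dimethoxybenzaldehyde | C[C@H](Oc1c(OC)cc(C=O)cc1OC)C(=O)c1cc(OC)c(O)c(OC)c1
F9 | step 6 | (R)-1-(3,4,5-trimethoxyphenyl)propan-2-ol | C[C@@H](O)Cc1cc(OC)c(OC)c(OC)c1
F10 | step 8 | (2S)-2-(4-ethenyl-2,6-dimethoxyphenoxy)-1-(3,4,5-trimethoxyphenyl)propan-1-one | C=Cc1cc(OC)c(O[C@@H](C)C(=O)c2cc(OC)c(OC)c(OC)c2)c(OC)c1
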